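Over the 12 h of this flask, the first thing I ask is how far E can carry the substrate.

- alder: G 0.10 M; L 0.10 M; E 0.22 M; D 33 µM; run made earlier
- flask: G 0.10 M; E 0.220 M; D 66 µM; L 0.10 M; time 12 h

alder run (percent of the G and L together charged)

| time / h | Q / % | J / % |
|---|---|---|
| 0.333 | 19.7 | 14.2 |
| 0.833 | 27.5 | 18.0 |
| 1.50 | 33.3 | 21.3 |
| 2.50 | 35.0 | 23.1 |

(scatter of a reading: 1 percentage point)

* Q and J together, in percent of the G and L charged together, at 12 h
* excess of Q over J in the product at 12 h
* whether the exchange between G and L keeps pace with the reaction: how far the product's excess at 12 h gets from its value without exchange to its value with instant exchange (above 80% keeps pace, below 20% hardly takes part, else lags behind)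

- D is single-handed; G and L are mirror images of each other, charged as a racemate, each of them at the stated concentration
- steps under discussion: E <-> X; E + D + G -> D + Q; E + D + L -> D + J; 2 D -> Z; G <-> L
- an excess is the difference of the two amounts in percent of their sum
- an excess is below zero if the other one leads
- no earlier run changes the charge of D; that part of a forecast is a guess

Each product molecule costs one E. The flask's charge of E is 110% of the charge of G and L together, and this ratio is what I carry: the reach. Q and J together cannot pass the smaller of the reach and 100%, so in this flask, with the reach above 100%, G and L together are the limiting reagent. The alder run has the same reach, 110%, yet it gains 3.5 percentage points between 1.50 h and 2.50 h and reads 58.1% at the end, well short of the reach. About 47.2% of its E is therefore not in product at that reading. I place this flask above that reading and below 100%; no earlier run changes the charge of D, so this placing is a guess.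

The forecast gives 75%, an excess of 19% and exchange that keeps pace, holding that “Doubling D under dimerisation adds only logarithmically”.

The flask gives 84.2% and an excess of 17.7%, and the exchange lags behind, getting 45% of the way.

    E ⇌ X (K = 5.50, k = 0.0197 min⁻¹)
    E + D + G → D + Q (k = 5280 M⁻² min⁻¹)
    E + D + L → D + J (k = 3000 M⁻² min⁻¹)
    2 D → Z (k = 19.5 M⁻¹ min⁻¹)
    G ⇌ L (k = 0.00503 min⁻¹)

The forward passing of E into X alone gives E a half-life of 0.59 h, the way back not counted, about equal to the 0.58 h of the step to J alone with the other concentrations held at their charge. At 12.0 h the flask's reach of 110% stands as 84.2% in product, 22.3% in X and 3.55% in E, all in fractions of the G and L charged.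

In the neighbour with 0.088 M of E, the reach is 44.0%, below 100%, so E sets the ceiling there. That flask gives 39.4%, with 4.08% in X and E down to 1.09% of its own charge.

All runs were generated by integration on assumed constants, and the scatter is random.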